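## Analysis of the target

Kazinol N (22) is an achiral 1,3-diarylpropane. Ring A is a 4-hydroxy-2-methoxyphenyl group, and three methylene groups join it to C6 of a 2,2-dimethyl-2H-chromene. The benzo ring of the chromene (ring B) carries a prenyl group on C5, the linker on C6, hydrogen on C7 and a free hydroxyl on C8, while C8a holds the pyran oxygen and C4a the vinylic carbon C4. There is no stereocentre and no double bond with E/Z isomerism, so the problem is purely one of regiochemistry on a benzene ring with five of six positions substituted. The sensitive groups are the C3=C4 double bond and the prenyl double bond (acid, electrophiles, hydrogenation), the electron-rich catechol monoether of ring B (oxidation), and the ring A methyl ether, which must stay while two other phenolic oxygens are set free. The difficulty is that C5 and C6 carry two different carbon substituents next to a catechol whose two oxygens have different fates, a pattern that electrophilic substitution of a catechol does not deliver cleanly. The plan rests on one feature: the oxygens on C8 and C8a are adjacent, C6 lies para to C8a, and C5 is bonded to a CH2 group. That is the substitution pattern of kojic acid (C5–OH, C4=O, C2–CH2OH) with its ring oxygen replaced by the carbon C6 that bears the linker.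

## Retrosynthetic reasoning

**Phenol release.** Target 22 is traced back to bis(allyl ether) 21. Only two O–allyl bonds are cut, and they are cut last because allyl ethers can be removed under neutral conditions that leave the methyl ether, the prenyl group and the chromene alone. The forward reaction must free both phenols without acid, hydride or hydrogen.

**Prenyl group.** In 21 the bond between the benzylic CH2 on C5 and the alkenyl carbon is cut, giving benzylic bromide 20 and an alkenyl organometallic. The cut is made there, and not at the aryl–CH2 bond, because C5 has no ortho hydroxyl to direct a prenylation and the CH2 is already present as a handle. Bromide 20 comes from alcohol 19, and 19 from silyl ether 18. The forward coupling must form an sp3–sp2 bond without touching two allyl aryl ethers.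

**Pyran ring.** Chromene 18 is opened at O1–C2 and C4–C4a to phenol 16 and enal 17. Nothing has to steer the ring closure: in 16 the hydroxyl that becomes O1 is free, the other catechol oxygen is capped as its allyl ether, and only one ortho carbon (the future C4a) carries hydrogen. Phenol 16 is arene 15 without its aryl silyl group.

**Ring B (key disconnection).** In arene 15 the two ring bonds of C6 (C6–C7 and C6–C5) are cut. C6 together with the linker and ring A becomes the ylide 11 of phosphonium salt 10, and the remaining five ring carbons with their oxygens become pyranone 3. This is the only cut that removes the pentasubstituted benzene from the problem. All the ring B substituents except the linker are already on 3 with the right neighbours, and the two oxygens are already told apart (carbonyl against allyl ether). The forward reaction has to exchange the ring oxygen of 3 for the ylide carbon: activation as pyrylium salt 12, addition to give 13, ring opening to keto ylide 14, and ring closure by olefination.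

**Pyranone 3.** It comes from kojic acid 1 by allylation of the enolic hydroxyl (allyl ether 2) and silylation of the primary alcohol. Both operations differentiate hydroxyls by acidity, so no selectivity problem arises.

**Phosphonium salt 10.** The P–C bond is cut to chloride 8 (through iodide 9). The aryl–CH2 bond of 8 is cut to Grignard reagent 7 and dihalide 6, whose bromide reacts and whose chloride is kept for the phosphorus. Reagent 7 comes from aryl bromide 5, the allyl ether of bromophenol 4, in which bromine already sits para to the hydroxyl and ortho to the methoxy group, as ring A requires.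

## Alternatives that were turned down

**Alternative 1:** The linker is cut between its middle carbon and the carbon attached to ring A, and the ring A oxygen that later becomes the methoxy group is temporarily tied to the benzylic carbon next to ring B. In the forward step a hindered Grignard base releases an ortho-quinone methide from carbonate A3, and this adds the ring B vinylarene A2 in a hetero-Diels–Alder reaction to give racemic flavan A1. The flavan ring then has to be opened reductively at its benzylic C–O bond, the liberated phenol methylated, and the chromene built afterwards.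
- For it: the cycloaddition is established chemistry on this substrate class, its regiochemistry is dependable, and the union is convergent. On the reliability of the key step this alternative is stronger than the chosen one.
- Against it: A2 is itself the pentasubstituted ring B, with prenyl group and differentiated catechol, so the real difficulty of the target is pushed into a long classical preparation of A2.
- Against it: a stereocentre is made only to be destroyed.
- Against it: the benzylic C–O cleavage must be reductive yet spare the prenyl double bond, which rules out hydrogenolysis.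
- Comparison: the chosen route offers instead a ring B that is assembled and joined to the linker in one operation from a commodity pyranone, and it should be several steps shorter overall.

**Alternative 2:** Ring B is cut across C8–C7 and C4a–C5 into a three-carbon dinucleophile, diene A5, and a three-carbon dielectrophile, enone A6. A strong Lewis acid would condense them in a formal [3+3] cyclisation to salicylate A4.
- For it: this is a known arene synthesis with predictable regiochemistry, it builds ring B de novo with all positions set, and the two oxygens emerge differentiated (free hydroxyl against benzyl ether). Its key step is better precedented than the chosen one.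
- Against it: the ester on the future C4a and the benzyloxyethyl group on C5 are only distant precursors of the pyran ring and the prenyl group. Each needs about three further steps of redox and olefination chemistry.
- Against it: the benzyl ether on the C8 oxygen must be exchanged before any alkene appears, because hydrogenolysis is then excluded.
- Against it: A6 demands regioselective formylation of a ketone with two different α-methylene groups.
- Comparison: the sequence should run well beyond fifteen steps. The chosen route gives the same de novo ring construction, but the pyranone supplies the CH2 handle at the right oxidation level and the oxygens already in their final roles.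

**Alternative 3:** Both the C6–linker bond and the C5–prenyl bond are cut from an intact chromene. In one palladium-catalysed relay with a strained bicyclic alkene as mediator, aryl iodide A8 would be alkylated at the ortho carbon by bromide A9 and coupled at the ipso carbon with allylic boronate A10, giving A7, the bis(methoxymethyl) ether of the target.
- For it: it is the most convergent plan, and A7 is one deprotection from Kazinol N. On step count this alternative is stronger than the chosen route.
- Against it: three selectivities must hold in one step. Ortho alkylation must precede ipso coupling, the allylic boron reagent can deliver the linear prenyl or the branched 1,1-dimethylallyl group, and the arylpalladium intermediate sits next to the chromene double bond and meets an alkyl halide with β-hydrogens.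
- Against it: A8 needs iodination at C5 in the presence of the reactive C3=C4 bond, and the end game is an acidic acetal cleavage on an acid-sensitive chromene.
- Comparison: the chosen route has one uncertain step without regiochemical ambiguity, after which only standard operations follow.

Key step: step 6

Remark: the target has no stereogenic element, so intermediates 13 and 14 are drawn without configuration; "allyl" stands for prop-2-en-1-yl throughout.

## Route

Step 1
Reactants: 1 kojic acid
Product: 2 5-(allyloxy)-2-(hydroxymethyl)-4H-pyran-4-one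
Conditions: allyl bromide, K2CO3, DMF, 50 °C
Reagents that add atoms: allyl bromide, C=CCBr
Why: The enolic 5-hydroxyl (pKa about 8) is far more acidic than the primary alcohol, so carbonate deprotonates only it and Williamson alkylation gives the mono-ether; the temperature is kept low because allyl ethers of this pyranone undergo Claisen rearrangement on strong heating.

Step 2
Reactants: 2 5-(allyloxy)-2-(hydroxymethyl)-4H-pyran-4-one
Product: 3 5-(allyloxy)-2-[(tert-butyldiphenylsilyloxy)methyl]-4H-pyran-4-one
Conditions: t-BuPh2SiCl, imidazole, DMF, rt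
Reagents that add atoms: tert-butylchlorodiphenylsilane, CC(C)(C)[Si](Cl)(c1ccccc1)c1ccccc1
Why: Standard imidazole-assisted silylation of a primary alcohol; the bulky t-BuPh2Si group is chosen to survive the silyl triflate, the amide base and the acidic chromene annulation, and to remain when the aryl silyl ether is cleaved in step 7.

Step 3
Reactants: 4 4-bromo-3-methoxyphenol
Product: 5 1-(allyloxy)-4-bromo-3-methoxybenzene
Conditions: allyl bromide, K2CO3, acetone, reflux
Reagents that add atoms: allyl bromide, C=CCBr
Why: Williamson etherification of the phenol; allyl is used on both phenols that must be free at the end because it is removed in step 12 without acid, hydride or hydrogen.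

Step 4
Reactants: 5 1-(allyloxy)-4-bromo-3-methoxybenzene; 6 1-bromo-4-chlorobutane
Product: 8 1-(allyloxy)-4-(4-chlorobutyl)-3-methoxybenzene, via aryl Grignard reagent 7 (not isolated)
Conditions: Mg, THF, 50 °C; then 6, Li2CuCl4 (3 mol%), THF, −10 °C to rt
Reagents that add atoms: none
Why: Magnesium insertion into the aryl bromide followed by copper-catalysed alkylation of the aryl Grignard reagent (Kochi-type coupling), which displaces bromide and leaves the less reactive chloride; at this temperature an aryl allyl ether is a much poorer electrophile than a primary bromide.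

Step 5
Reactants: 8 1-(allyloxy)-4-(4-chlorobutyl)-3-methoxybenzene
Product: 10 [4-(4-allyloxy-2-methoxyphenyl)butyl]triphenylphosphonium iodide, via 4-arylbutyl iodide 9 (not isolated)
Conditions: NaI, PPh3, MeCN, reflux
Reagents that add atoms: triphenylphosphine, c1ccc(cc1)P(c1ccccc1)c1ccccc1; sodium iodide, [Na+].[I-]
Why: Finkelstein exchange in the same flask turns the chloride into the more reactive iodide 9, which quaternises PPh3 by SN2 substitution; NaCl precipitates from MeCN, so the salt is obtained as the iodide.

Step 6
Reactants: 3 5-(allyloxy)-2-[(tert-butyldiphenylsilyloxy)methyl]-4H-pyran-4-one; 10 [4-(4-allyloxy-2-methoxyphenyl)butyl]triphenylphosphonium iodide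
Product: 15 1-(allyloxy)-2-(tert-butyldimethylsilyloxy)-4-[(tert-butyldiphenylsilyloxy)methyl]-5-[3-(4-allyloxy-2-methoxyphenyl)propyl]benzene, via phosphorus ylide 11 (not isolated), via 4-silyloxypyrylium triflate 12 (not isolated), via 2H-pyranylphosphonium triflate 13 (not isolated), via open-chain keto ylide 14 (not isolated)
Conditions: 3, t-BuMe2SiOTf (1.05 equiv), CH2Cl2, rt; 10, KN(SiMe3)2 (1.0 equiv), THF, −78 to 0 °C; ylide added to the pyrylium salt at −78 °C; KN(SiMe3)2 (1.1 equiv), −78 °C to rt, then 45 °C
Reagents that add atoms: tert-butyldimethylsilyl trifluoromethanesulfonate, CC(C)(C)[Si](C)(C)OS(=O)(=O)C(F)(F)F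
Why: Proposed new method: O-silylation of pyranone 3 gives pyrylium salt 12, ylide 11 adds to an α-carbon to give adduct 13, the second equivalent of base turns 13 into keto ylide 14 by opening of the 2H-pyran (retro-oxa-6π reaction or the equivalent β-elimination of the ring oxygen), and 14 closes by intramolecular Wittig olefination with loss of Ph3PO, so that the ylide carbon takes the place of the ring oxygen. The closest known reaction types are the conversion of 2,4,6-trisubstituted pyrylium salts into benzenes by alkylidenephosphoranes and the addition of carbon nucleophiles to 4-silyloxypyrylium ions generated from 4-pyranones with silyl triflates; their union on a pyranone with a free α-position and an α-CH2O group is not precedented. Ring B closes as a six-membered carbocycle by 6-exo-trig attack of the ylide carbon on the ketone carbonyl, and collapse of the oxaphosphetane makes the last ring double bond and with it the aromatic ring. No stereocentre remains, since the two stereocentres of 13 are erased on ring opening and aromatisation. The selectivity needed is carbon–carbon bond formation at an α-carbon of 12 in preference to proton removal from the CH2OSi group, attack at silicon or attack at C4; the low temperature, the bulk of both silyl groups and the donor oxygen on C4 should secure it. Which α-carbon is attacked does not matter, because addition at C6 (shown, the unhindered CH) or at C2 leads through a ketone or an aldehyde to the same arene, the ylide carbon ending up bonded to both. The geometry needed for closure is within reach because 14 is a delocalised phosphonium dienolate whose carbon–carbon bonds can rotate, and any aryl silyl ether lost on the way would surface as phenol 16, the next intermediate.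

Step 7
Reactants: 15 1-(allyloxy)-2-(tert-butyldimethylsilyloxy)-4-[(tert-butyldiphenylsilyloxy)methyl]-5-[3-(4-allyloxy-2-methoxyphenyl)propyl]benzene
Product: 16 2-(allyloxy)-5-[(tert-butyldiphenylsilyloxy)methyl]-4-[3-(4-allyloxy-2-methoxyphenyl)propyl]phenol
Conditions: K2CO3 (0.3 equiv), MeOH, rt
Reagents that add atoms: none
Why: Aryl silyl ethers undergo methoxide-mediated transsilylation under conditions that leave the hindered primary alkyl t-BuPh2Si ether and the allyl ethers untouched, because phenoxide is the better leaving group.

Step 8
Reactants: 16 2-(allyloxy)-5-[(tert-butyldiphenylsilyloxy)methyl]-4-[3-(4-allyloxy-2-methoxyphenyl)propyl]phenol; 17 3-methylbut-2-enal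
Product: 18 8-(allyloxy)-5-[(tert-butyldiphenylsilyloxy)methyl]-6-[3-(4-allyloxy-2-methoxyphenyl)propyl]-2,2-dimethyl-2H-chromene
Conditions: PhB(OH)2, AcOH, toluene, reflux (Dean–Stark)
Reagents that add atoms: none
Why: Phenylboronic acid-templated ortho-hydroxyalkylation of the phenol by the enal, followed by dehydration and oxa-6π electrocyclisation, is a known chromene annulation for phenols that are not strongly activated; only one ortho carbon of 16 carries hydrogen, so the ring can close only at C4a.

Step 9
Reactants: 18 8-(allyloxy)-5-[(tert-butyldiphenylsilyloxy)methyl]-6-[3-(4-allyloxy-2-methoxyphenyl)propyl]-2,2-dimethyl-2H-chromene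
Product: 19 {8-(allyloxy)-6-[3-(4-allyloxy-2-methoxyphenyl)propyl]-2,2-dimethyl-2H-chromen-5-yl}methanol
Conditions: n-Bu4NF, THF, 0 °C to rt
Reagents that add atoms: none
Why: Fluoride-induced cleavage of the silyl ether, driven by the Si–F bond; allyl ethers and the chromene are inert to fluoride.

Step 10
Reactants: 19 {8-(allyloxy)-6-[3-(4-allyloxy-2-methoxyphenyl)propyl]-2,2-dimethyl-2H-chromen-5-yl}methanol
Product: 20 8-(allyloxy)-5-(bromomethyl)-6-[3-(4-allyloxy-2-methoxyphenyl)propyl]-2,2-dimethyl-2H-chromene
Conditions: CBr4, PPh3, CH2Cl2, 0 °C; filtered through a short silica pad and used at once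
Reagents that add atoms: tetrabromomethane, BrC(Br)(Br)Br
Why: Appel bromination converts the benzylic alcohol into the bromide under neutral conditions, avoiding acid that could ionise this para-alkoxybenzylic position or add to the chromene double bond.

Step 11
Reactants: 20 8-(allyloxy)-5-(bromomethyl)-6-[3-(4-allyloxy-2-methoxyphenyl)propyl]-2,2-dimethyl-2H-chromene
Product: 21 8-(allyloxy)-6-[3-(4-allyloxy-2-methoxyphenyl)propyl]-2,2-dimethyl-5-(3-methylbut-2-en-1-yl)-2H-chromene
Conditions: 2-methylprop-1-enylmagnesium bromide, CuI (10 mol%), THF, −30 to 0 °C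
Reagents that add atoms: 2-methylprop-1-enylmagnesium bromide, CC(C)=C[Mg]Br
Why: Copper-catalysed cross-coupling of a benzylic bromide with an alkenyl Grignard reagent forms the CH2–CH= bond of the prenyl group with the trisubstituted double bond already in place; a palladium-free coupling is chosen because zerovalent palladium could ionise the two allyl aryl ethers.

Step 12
Reactants: 21 8-(allyloxy)-6-[3-(4-allyloxy-2-methoxyphenyl)propyl]-2,2-dimethyl-5-(3-methylbut-2-en-1-yl)-2H-chromene
Product: 22 Kazinol N, 6-[3-(4-hydroxy-2-methoxyphenyl)propyl]-2,2-dimethyl-5-(3-methylbut-2-en-1-yl)-2H-chromen-8-ol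
Conditions: Pd(PPh3)4 (5 mol%), morpholine, THF, rt
Reagents that add atoms: none
Why: Tsuji–Trost-type deallylation: zerovalent palladium inserts into both allyl–oxygen bonds and morpholine takes up the allyl groups, which frees the two phenols under neutral conditions that leave the methyl ether, the prenyl group and the chromene untouched.

## Compound list

1 | kojic acid, 5-hydroxy-2-(hydroxymethyl)-4H-pyran-4-one | O=c1cc(CO)occ1O | starting material
2 | 5-(allyloxy)-2-(hydroxymethyl)-4H-pyran-4-one | C=CCOc1coc(CO)cc1=O | intermediate
3 | 5-(allyloxy)-2-[(tert-butyldiphenylsilyloxy)methyl]-4H-pyran-4-one | C=CCOc1coc(CO[Si](c2ccccc2)(c2ccccc2)C(C)(C)C)cc1=O | intermediate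
4 | 4-bromo-3-methoxyphenol | COc1cc(O)ccc1Br | starting material
5 | 1-(allyloxy)-4-bromo-3-methoxybenzene | C=CCOc1ccc(Br)c(OC)c1 | intermediate
6 | 1-bromo-4-chlorobutane | ClCCCCBr | starting material
7 | [4-(allyloxy)-2-methoxyphenyl]magnesium bromide (not isolated) | C=CCOc1ccc([Mg]Br)c(OC)c1 | intermediate
8 | 1-(allyloxy)-4-(4-chlorobutyl)-3-methoxybenzene | C=CCOc1ccc(CCCCCl)c(OC)c1 | intermediate
9 | 1-(allyloxy)-4-(4-iodobutyl)-3-methoxybenzene (not isolated) | C=CCOc1ccc(CCCCI)c(OC)c1 | intermediate
10 | [4-(4-allyloxy-2-methoxyphenyl)butyl]triphenylphosphonium iodide | COc1cc(OCC=C)ccc1CCCC[P+](c1ccccc1)(c1ccccc1)c1ccccc1.[I-] | intermediate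
11 | [4-(4-allyloxy-2-methoxyphenyl)butylidene]triphenyl-λ5-phosphane (not isolated) | COc1cc(OCC=C)ccc1CCCC=P(c1ccccc1)(c1ccccc1)c1ccccc1 | intermediate
12 | 5-(allyloxy)-4-(tert-butyldimethylsilyloxy)-2-[(tert-butyldiphenylsilyloxy)methyl]pyrylium trifluoromethanesulfonate (not isolated) | C=CCOc1c[o+]c(CO[Si](c2ccccc2)(c2ccccc2)C(C)(C)C)cc1O[Si](C)(C)C(C)(C)C.[O-]S(=O)(=O)C(F)(F)F | intermediate
13 | {1-[3-(allyloxy)-4-(tert-butyldimethylsilyloxy)-6-[(tert-butyldiphenylsilyloxy)methyl]-2H-pyran-2-yl]-4-(4-allyloxy-2-methoxyphenyl)butyl}triphenylphosphonium trifluoromethanesulfonate (diastereomer mixture, not isolated) | C=CCOC1=C(O[Si](C)(C)C(C)(C)C)C=C(CO[Si](c2ccccc2)(c2ccccc2)C(C)(C)C)OC1C(CCCc1ccc(OCC=C)cc1OC)[P+](c1ccccc1)(c1ccccc1)c1ccccc1.[O-]S(=O)(=O)C(F)(F)F | intermediate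
14 | 5-(allyloxy)-10-(4-allyloxy-2-methoxyphenyl)-4-(tert-butyldimethylsilyloxy)-1-(tert-butyldiphenylsilyloxy)-7-(triphenyl-λ5-phosphanylidene)deca-3,5-dien-2-one (double-bond geometry mobile, not isolated) | C=CCOC(=CC(CCCc1ccc(OCC=C)cc1OC)=P(c1ccccc1)(c1ccccc1)c1ccccc1)C(O[Si](C)(C)C(C)(C)C)=CC(=O)CO[Si](c1ccccc1)(c1ccccc1)C(C)(C)C | intermediate
15 | 1-(allyloxy)-2-(tert-butyldimethylsilyloxy)-4-[(tert-butyldiphenylsilyloxy)methyl]-5-[3-(4-allyloxy-2-methoxyphenyl)propyl]benzene | C=CCOc1ccc(CCCc2cc(OCC=C)c(O[Si](C)(C)C(C)(C)C)cc2CO[Si](c2ccccc2)(c2ccccc2)C(C)(C)C)c(OC)c1 | intermediate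
16 | 2-(allyloxy)-5-[(tert-butyldiphenylsilyloxy)methyl]-4-[3-(4-allyloxy-2-methoxyphenyl)propyl]phenol | C=CCOc1ccc(CCCc2cc(OCC=C)c(O)cc2CO[Si](c2ccccc2)(c2ccccc2)C(C)(C)C)c(OC)c1 | intermediate
17 | 3-methylbut-2-enal | CC(C)=CC=O | starting material
18 | 8-(allyloxy)-5-[(tert-butyldiphenylsilyloxy)methyl]-6-[3-(4-allyloxy-2-methoxyphenyl)propyl]-2,2-dimethyl-2H-chromene | COc1cc(OCC=C)ccc1CCCc1cc(OCC=C)c2c(c1CO[Si](c3ccccc3)(c3ccccc3)C(C)(C)C)C=CC(C)(C)O2 | intermediate
19 | {8-(allyloxy)-6-[3-(4-allyloxy-2-methoxyphenyl)propyl]-2,2-dimethyl-2H-chromen-5-yl}methanol | COc1cc(OCC=C)ccc1CCCc1cc(OCC=C)c2c(c1CO)C=CC(C)(C)O2 | intermediate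
20 | 8-(allyloxy)-5-(bromomethyl)-6-[3-(4-allyloxy-2-methoxyphenyl)propyl]-2,2-dimethyl-2H-chromene | COc1cc(OCC=C)ccc1CCCc1cc(OCC=C)c2c(c1CBr)C=CC(C)(C)O2 | intermediate
21 | 8-(allyloxy)-6-[3-(4-allyloxy-2-methoxyphenyl)propyl]-2,2-dimethyl-5-(3-methylbut-2-en-1-yl)-2H-chromene | COc1cc(OCC=C)ccc1CCCc1cc(OCC=C)c2c(c1CC=C(C)C)C=CC(C)(C)O2 | intermediate
22 | Kazinol N, 6-[3-(4-hydroxy-2-methoxyphenyl)propyl]-2,2-dimethyl-5-(3-methylbut-2-en-1-yl)-2H-chromen-8-ol | COc1cc(O)ccc1CCCc1cc(O)c2c(c1CC=C(C)C)C=CC(C)(C)O2 | target

## Step count and least certain steps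

Total: 12 steps. Longest linear sequence: 10 steps (steps 3, 4, 5, 6, 7, 8, 9, 10, 11, 12, from bromophenol 4). The kojic acid branch joins after 2 steps.

**Step 6 (key step, proposed new method).**
- What may go wrong: proton abstraction from the CH2OSi group of pyrylium salt 12 by the basic ylide instead of carbon–carbon bond formation; transfer of the silyl group from 12 to the ylide; slow olefination of keto ylide 14, leaving the open-chain dienone to oligomerise.
- Fallback (known chemistry only, from aryl bromide 5 back to phenol 16). Ring B is taken from a conventional benzene and the linker is attached by the coupling type already used in step 4.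
- Ring A part: Grignard reagent 7, made from 5 as in step 4, should be alkylated with 1-bromo-3-chloropropane (Li2CuCl4 cat.) to 1-(allyloxy)-4-(3-chloropropyl)-3-methoxybenzene F1. NaI in refluxing acetone should convert it into 1-(allyloxy)-4-(3-iodopropyl)-3-methoxybenzene F2.
- Ring B part: commercial 3,4-dihydroxybenzaldehyde should be allylated at its more acidic 4-hydroxyl (allyl bromide, NaHCO3, NaI, DMF) to 4-(allyloxy)-3-hydroxybenzaldehyde F3 and reduced with NaBH4 to 2-(allyloxy)-5-(hydroxymethyl)phenol F4. N-Iodosuccinimide should iodinate para to the free hydroxyl, giving 2-(allyloxy)-5-(hydroxymethyl)-4-iodophenol F5. Silylation of both hydroxyls (t-BuPh2SiCl, imidazole) should give tert-butyl{[4-(allyloxy)-5-(tert-butyldiphenylsilyloxy)-2-iodophenyl]methoxy}diphenylsilane F6.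
- Union: iodine–magnesium exchange (i-PrMgCl·LiCl, THF, −20 °C) should give {5-(allyloxy)-4-(tert-butyldiphenylsilyloxy)-2-[(tert-butyldiphenylsilyloxy)methyl]phenyl}magnesium chloride F7. Alkylation with F2 under Li2CuCl4 catalysis should give 1-(allyloxy)-2-(tert-butyldiphenylsilyloxy)-4-[(tert-butyldiphenylsilyloxy)methyl]-5-[3-(4-allyloxy-2-methoxyphenyl)propyl]benzene F8. K2CO3 in MeOH should then remove only the aryl silyl group and deliver 16.
- Cost: this replaces steps 1, 2, 5, 6 and 7 at the price of a longer sequence, and it relies on para-selective iodination of F4.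

**Step 8 (chromene annulation).**
- What may go wrong: sluggish ortho-hydroxyalkylation at the one free position, which is flanked by the silyloxymethyl group, so that self-condensation of the enal and acid-induced loss of the benzylic silyl ether on prolonged heating take over.
- Fallback (from 16 back to 18): O-alkylation of 16 with 3-chloro-3-methylbut-1-yne (CuCl2·2H2O cat., DBU, MeCN, 0 °C) should give the aryl propargyl ether 1-(allyloxy)-4-[(tert-butyldiphenylsilyloxy)methyl]-2-[(2-methylbut-3-yn-2-yl)oxy]-5-[3-(4-allyloxy-2-methoxyphenyl)propyl]benzene F9. Heating in xylene at 140 °C should give 18 by aromatic propargyl Claisen rearrangement, 1,5-hydrogen shift and oxa-6π closure. The gem-dimethyl propargyl ether rearranges well below the temperature at which the two allyl aryl ethers do.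

**Step 11 (prenyl coupling, including the labile bromide 20).**
- What may go wrong: ionisation and self-alkylation of the para-alkoxybenzylic bromide before it couples, and Wurtz-type homocoupling of the benzylic partner under copper catalysis.
- Fallback (from alcohol 19 back to 21, avoiding any benzylic halide; the alkene is formed last by olefination). MnO2 in CH2Cl2 should oxidise 19 to 8-(allyloxy)-6-[3-(4-allyloxy-2-methoxyphenyl)propyl]-2,2-dimethyl-2H-chromene-5-carbaldehyde F10. Wittig reaction with the ylide from (methoxymethyl)triphenylphosphonium chloride and KN(SiMe3)2 should give the enol ether 8-(allyloxy)-5-(2-methoxyethenyl)-6-[3-(4-allyloxy-2-methoxyphenyl)propyl]-2,2-dimethyl-2H-chromene F11 as an E/Z mixture. Brief hydrolysis with dilute HCl in THF should give {8-(allyloxy)-6-[3-(4-allyloxy-2-methoxyphenyl)propyl]-2,2-dimethyl-2H-chromen-5-yl}acetaldehyde F12. Wittig reaction with the ylide from isopropyltriphenylphosphonium iodide and n-BuLi should then give 21.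

**Step 4 (Grignard alkylation).**
- What may go wrong: copper-mediated allylic substitution of the allyl ether by the aryl nucleophile and biaryl formation, both of which consume reagent 7.
- Fallback (from bromophenol 4 back to chloride 8; the allyl group is introduced only after the carbon–carbon bond is made). i-Pr3SiCl and imidazole should give (4-bromo-3-methoxyphenoxy)tri(propan-2-yl)silane F13. Mg in THF should give [2-methoxy-4-(triisopropylsilyloxy)phenyl]magnesium bromide F14. Alkylation with 6 under Li2CuCl4 catalysis should give [4-(4-chlorobutyl)-3-methoxyphenoxy]tri(propan-2-yl)silane F15. n-Bu4NF at 0 °C should give 4-(4-chlorobutyl)-3-methoxyphenol F16, and allyl bromide with K2CO3 in acetone should give 8.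

## Further compounds

F1 | step 6 | 1-(allyloxy)-4-(3-chloropropyl)-3-methoxybenzene | C=CCOc1ccc(CCCCl)c(OC)c1
F2 | step 6 | 1-(allyloxy)-4-(3-iodopropyl)-3-methoxybenzene | C=CCOc1ccc(CCCI)c(OC)c1
F3 | step 6 | 4-(allyloxy)-3-hydroxybenzaldehyde | C=CCOc1ccc(C=O)cc1O
F4 | step 6 | 2-(allyloxy)-5-(hydroxymethyl)phenol | C=CCOc1ccc(CO)cc1O
F5 | step 6 | 2-(allyloxy)-5-(hydroxymethyl)-4-iodophenol | C=CCOc1cc(I)c(CO)cc1O
F6 | step 6 | tert-butyl{[4-(allyloxy)-5-(tert-butyldiphenylsilyloxy)-2-iodophenyl]methoxy}diphenylsilane | C=CCOc1cc(I)c(CO[Si](c2ccccc2)(c2ccccc2)C(C)(C)C)cc1O[Si](c1ccccc1)(c1ccccc1)C(C)(C)C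
F7 | step 6 | {5-(allyloxy)-4-(tert-butyldiphenylsilyloxy)-2-[(tert-butyldiphenylsilyloxy)methyl]phenyl}magnesium chloride | C=CCOc1cc([Mg]Cl)c(CO[Si](c2ccccc2)(c2ccccc2)C(C)(C)C)cc1O[Si](c1ccccc1)(c1ccccc1)C(C)(C)C
F8 | step 6 | 1-(allyloxy)-2-(tert-butyldiphenylsilyloxy)-4-[(tert-butyldiphenylsilyloxy)methyl]-5-[3-(4-allyloxy-2-methoxyphenyl)propyl]benzene | C=CCOc1ccc(CCCc2cc(OCC=C)c(O[Si](c3ccccc3)(c3ccccc3)C(C)(C)C)cc2CO[Si](c2ccccc2)(c2ccccc2)C(C)(C)C)c(OC)c1
F9 | step 8 | 1-(allyloxy)-4-[(tert-butyldiphenylsilyloxy)methyl]-2-[(2-methylbut-3-yn-2-yl)oxy]-5-[3-(4-allyloxy-2-methoxyphenyl)propyl]benzene | C=CCOc1ccc(CCCc2cc(OCC=C)c(OC(C)(C)C#C)cc2CO[Si](c2ccccc2)(c2ccccc2)C(C)(C)C)c(OC)c1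
F10 | step 11 | 8-(allyloxy)-6-[3-(4-allyloxy-2-methoxyphenyl)propyl]-2,2-dimethyl-2H-chromene-5-carbaldehyde | COc1cc(OCC=C)ccc1CCCc1cc(OCC=C)c2c(c1C=O)C=CC(C)(C)O2
F11 | step 11 | 8-(allyloxy)-5-(2-methoxyethenyl)-6-[3-(4-allyloxy-2-methoxyphenyl)propyl]-2,2-dimethyl-2H-chromene (E/Z mixture) | COc1cc(OCC=C)ccc1CCCc1cc(OCC=C)c2c(c1C=COC)C=CC(C)(C)O2
F12 | step 11 | {8-(allyloxy)-6-[3-(4-allyloxy-2-methoxyphenyl)propyl]-2,2-dimethyl-2H-chromen-5-yl}acetaldehyde | COc1cc(OCC=C)ccc1CCCc1cc(OCC=C)c2c(c1CC=O)C=CC(C)(C)O2
F13 | step 4 | (4-bromo-3-methoxyphenoxy)tri(propan-2-yl)silane | COc1cc(O[Si](C(C)C)(C(C)C)C(C)C)ccc1Br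
F14 | step 4 | [2-methoxy-4-(triisopropylsilyloxy)phenyl]magnesium bromide | COc1cc(O[Si](C(C)C)(C(C)C)C(C)C)ccc1[Mg]Br
F15 | step 4 | [4-(4-chlorobutyl)-3-methoxyphenoxy]tri(propan-2-yl)silane | COc1cc(O[Si](C(C)C)(C(C)C)C(C)C)ccc1CCCCCl
F16 | step 4 | 4-(4-chlorobutyl)-3-methoxyphenol | COc1cc(O)ccc1CCCCCl
A1 | alternative 1 | 2-[4-(methoxymethoxy)-2-(3-methylbut-2-en-1-yl)-5-(triisopropylsilyloxy)phenyl]-7-(triisopropylsilyloxy)chromane (racemic, one enantiomer drawn) | CC(C)[Si](Oc1ccc2CC[C@@H](c3cc(O[Si](C(C)C)(C(C)C)C(C)C)c(OCOC)cc3CC=C(C)C)Oc2c1)(C(C)C)C(C)C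
A2 | alternative 1 | 1-ethenyl-4-(methoxymethoxy)-2-(3-methylbut-2-en-1-yl)-5-(triisopropylsilyloxy)benzene | C=Cc1cc(O[Si](C(C)C)(C(C)C)C(C)C)c(OCOC)cc1CC=C(C)C
A3 | alternative 1 | tert-butyl [2-(hydroxymethyl)-5-(triisopropylsilyloxy)phenyl] carbonate | CC(C)(C)OC(=O)Oc1cc(O[Si](C(C)C)(C(C)C)C(C)C)ccc1CO
A4 | alternative 2 | methyl 3-(benzyloxy)-6-[2-(benzyloxy)ethyl]-2-hydroxy-5-{3-[2-methoxy-4-(triisopropylsilyloxy)phenyl]propyl}benzoate | COC(=O)c1c(O)c(OCc2ccccc2)cc(CCCc2ccc(O[Si](C(C)C)(C(C)C)C(C)C)cc2OC)c1CCOCc1ccccc1
A5 | alternative 2 | 4-(benzyloxy)-1-methoxy-1,3-bis(trimethylsilyloxy)buta-1,3-diene | COC(O[Si](C)(C)C)=CC(O[Si](C)(C)C)=COCc1ccccc1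
A6 | alternative 2 | 1-(benzyloxy)-7-[2-methoxy-4-(triisopropylsilyloxy)phenyl]-4-[(trimethylsilyloxy)methylidene]heptan-3-one | C[Si](C)(C)OC=C(CCCc1ccc(O[Si](C(C)C)(C(C)C)C(C)C)cc1OC)C(=O)CCOCc1ccccc1
A7 | alternative 3 | bis(methoxymethyl) ether of Kazinol N, 8-(methoxymethoxy)-6-{3-[2-methoxy-4-(methoxymethoxy)phenyl]propyl}-2,2-dimethyl-5-(3-methylbut-2-en-1-yl)-2H-chromene | COCOc1ccc(CCCc2cc(OCOC)c3OC(C)(C)C=Cc3c2CC=C(C)C)c(OC)c1
A8 | alternative 3 | 5-iodo-8-(methoxymethoxy)-2,2-dimethyl-2H-chromene | COCOc1ccc(I)c2C=CC(C)(C)Oc12
A9 | alternative 3 | 1-(3-bromopropyl)-2-methoxy-4-(methoxymethoxy)benzene | COCOc1ccc(CCCBr)c(OC)c1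
A10 | alternative 3 | 4,4,5,5-tetramethyl-2-(3-methylbut-2-en-1-yl)-1,3,2-dioxaborolane | CC(C)=CCB1OC(C)(C)C(C)(C)O1
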